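(The readings were computed with constants of no real substance.)

Slowness is what lets us reckon with a mean: the east run took 8.00 h to turn 36.7% of its Q into X, so one average may stand in for the curve. Dividing that fraction by the fraction of J on Q and by the time gives 91.8 /h, the mean turnover rate: turnovers of J per hour over a whole run.

| setting | south-west | south | east | flask |
|---|---|---|---|---|
| Q | 0.010 M | 0.010 M | 0.020 M | 0.010 M |
| L | 4.3 mM (held) | 4.3 mM (held) | 4.3 mM (held) | 4.3 mM (held) |
| J | 0.025 mol% | 0.038 mol% | 0.05 mol% | 0.05 mol% |
| remark | run made earlier | run made earlier | run made earlier |  |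
| time |  |  |  | 12 h |

- south-west (time / h: X / %, Q / %): 0.667: 1.5, 100.2; 2.00: 3.8, 96.4; 3.00: 5.4, 94.6; 5.00: 11.9, 89.6; 8.00: 18.4, 80.2
- south (time / h: X / %, Q / %): 0.500: 0, 99.1; 1.00: 1.5, 98.2; 2.00: 4.5, 94.5; 4.00: 10.6, 86.2; 8.00: 27.0, 70.7
- east (time / h: X / %, Q / %): 0.500: 0, 98.0; 1.00: 0.8, 98.5; 2.00: 7.7, 92.1; 4.00: 16.0, 82.9; 8.00: 36.7, 65.2

(each reading ± 1 percentage point)

* how much X there is at 12 h, in percent of the Q charged
* the change that raises the amount of X at 12 h, in percent of the Q charged most ("none" if none brings more than 2 percentage points) (blue / teal / violet / none)
* amount of X at 12 h, in percent of the Q charged, after violet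

- at the start none of L is in solution

- blue: doubling the transfer coefficient of L, all else as stated
- teal: doubling the saturation concentration of L, all else as stated
- violet: doubling the amount of J, all else as stated

The flask looks nearly like the east run, with the same loading of J but half the Q. The south-west and south runs, at the flask's Q, give 92.0 /h and 88.8 /h, close to the east value, so we expect the flask to follow the east run in fractions of its charge. It should end above the east run's last reading because it runs 12 h rather than 8.00 h: the mean gives 55.0%.

Now the error of the mean. The east run's first 2.00 h averaged 77.0 /h, and its last stretch 104 /h. Carrying that stretch on gives 57.4%. But our figure leaves 45.0% of the Q, below the 65.2% the east run held at its last reading, so the flask goes beyond what that stretch shows, and we do not carry it on but stay with 55.0%. Doubling J would give 110% by the mean, beyond the charge, so the straight line fails there; we still expect violet to lead, though the three runs held L at 4.3 mM.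

The forecast, reading the rate as “about zero order in Q”, gave 54% (48% to 60%), chose violet, and gave 90% (74% to 99%) after it.

The flask gives 52.6%. The best change is violet, gaining 29 percentage points against 9.7 points for teal and 4.2 points for blue, and it reaches 81.2%.

    L ⇌ D, rate k1*(csat - [D]) (kL = 1.20 × 10⁻⁴ /s)
    Q + Z → E (k = 8.20 /M/s)
    D + J → Z (k = 26.0 /M/s)
    E → J + X (k = 0.130 /s)

The flask's own mean turnover rate is 87.7 /h, a little below our 91.8 /h. At 3.96 h the step from Q + Z to E gives Q a half-life of 12 h, about the 12 h asked, and gives Z a half-life of 0.17 min; at 12.0 h the flask holds 47.4% of Q. For the neighbour with 0.013 mol% of J, read at the same time, the mean turnover rate gives 14.3%; the computed amount of X is 16.4%.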